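**Plan**

1. Target 33 is a longipin-2-en-1-one (longipinane numbering): a bicyclo[3.1.1]hept-3-en-2-one (C1–C5, C10, C11) whose one-carbon bridges C5 and C10 are spanned by C6–C9, carrying O7-tiglate and O9-angelate trans-1,3 on the seven-membered ring.
2. Cuts, in order: O9–angeloyl; then in one operation C7–C8, C9–H and O7–acyl (aldol–Tishchenko) back to keto-aldehyde 26 and tiglaldehyde; then C5–C6 (nitrile anion onto a cyclobutanone); then C5–C11 and C4–C10 (intramolecular vinylketene [2+2]); then C1–C2 (vinylogous Mukaiyama aldol).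
3. Enabling feature: C9 lies between quaternary C10 and C8, and C7 between quaternary C6 and C8, so the C9 methyl ketone enolises only toward C8 and the C7 aldehyde not at all. The anti-1,3-diol with two different esters is the retron of an aldol–Tishchenko reaction, which puts the acyl group on the aldol oxygen (O7) and leaves O9 free.
4. Forward: acyclic dienynoic acid, then cyclobutane and six-membered ring together ([2+2]), then the two side arms, then the seven-membered ring last, then the angelate.
5. Stereochemistry: the C1 carbinol from the asymmetric vinylogous aldol steers the [2+2] (C4, C10, C11) and is later oxidised away; E-alkene geometry puts the C10 methyl syn to the enone bridge; C5 by H-atom transfer under the bridge; C7 by the chiral lanthanum catalyst; C9 by intramolecular 1,3-anti hydride delivery.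

Key step: step 14

Remark (assumption): in the two catalyst-controlled steps (4 and 14) the substrate has no competing facial bias, so the catalyst antipode written for step 4 is an assumption; the other antipode is used unchanged if a first run shows the opposite sense. In step 14 the sense of induction is not assigned in advance but read from a first run.

**Route**

Step 1
Reactants: 1 (E)-3-methylpent-2-en-4-yn-1-ol
Product: 4 (E)-5-(tert-butyldimethylsilyl)-3-methylpent-2-en-4-yn-1-ol, via dilithio derivative 2 (not isolated), via bis-silyl ether 3 (not isolated)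
Conditions: n-BuLi (2.2 equiv), THF, −78 °C; TBSCl (2.3 equiv), −78 °C → rt; then PPTS (cat.), MeOH, rt
Reagents that add atoms: tert-butyldimethylsilyl chloride, CC(C)(C)[Si](C)(C)Cl
Why: C- and O-silylation of the dianion followed by selective acid-catalysed methanolysis of the primary allylic silyl ether should leave the base-stable alkynylsilane that masks the acidic C–H through steps 6–10.

Step 2
Reactants: 4 (E)-5-(tert-butyldimethylsilyl)-3-methylpent-2-en-4-yn-1-ol
Product: 5 (E)-5-(tert-butyldimethylsilyl)-3-methylpent-2-en-4-ynal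
Conditions: MnO2 (activated, excess), CH2Cl2, rt
Reagents that add atoms: none
Why: Allylic oxidation with manganese dioxide should stop at the enal and keep the E geometry.

Step 3
Reactants: 6 methyl 3-methylbut-2-enoate
Product: 8 1-methoxy-3-methyl-1-(tert-butyldimethylsilyloxy)buta-1,3-diene, via lithium dienolate 7 (not isolated)
Conditions: LDA, THF/DMPU, −78 °C; TBSCl, −78 °C → rt
Reagents that add atoms: tert-butyldimethylsilyl chloride, CC(C)(C)[Si](C)(C)Cl
Why: γ-Deprotonation of the senecioate and O-silylation of the dienolate is the standard route to the silyl dienol ether needed for a vinylogous Mukaiyama aldol.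

Step 4
Reactants: 5 (E)-5-(tert-butyldimethylsilyl)-3-methylpent-2-en-4-ynal; 8 1-methoxy-3-methyl-1-(tert-butyldimethylsilyloxy)buta-1,3-diene
Product: 10 methyl (2E,5S,6E)-9-(tert-butyldimethylsilyl)-5-hydroxy-3,7-dimethylnona-2,6-dien-8-ynoate, via trichlorosilyl ether 9 (not isolated)
Conditions: SiCl4 (1.1 equiv), (S,S)-binaphthyldiamine-derived bisphosphoramide (2 mol%), i-Pr2NEt (10 mol%), CH2Cl2, −78 °C; aq. NaHCO3
Reagents that add atoms: none
Why: The Lewis-base-activated SiCl4 vinylogous Mukaiyama aldol of ester dienolates with conjugated aldehydes should give the γ-adduct as the E-enoate, with the catalyst alone setting C5 (S) on this achiral aldehyde.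

Step 5
Reactants: 10 methyl (2E,5S,6E)-9-(tert-butyldimethylsilyl)-5-hydroxy-3,7-dimethylnona-2,6-dien-8-ynoate
Product: 11 methyl (2E,5S,6E)-9-(tert-butyldimethylsilyl)-5-(tert-butyldimethylsilyloxy)-3,7-dimethylnona-2,6-dien-8-ynoate
Conditions: TBSCl, imidazole, DMF, rt
Reagents that add atoms: tert-butyldimethylsilyl chloride, CC(C)(C)[Si](C)(C)Cl
Why: Silylation of the secondary allylic alcohol blocks it during acid chloride and ketene formation and prevents isomerisation or lactonisation of the hydroxy enoate.

Step 6
Reactants: 11 methyl (2E,5S,6E)-9-(tert-butyldimethylsilyl)-5-(tert-butyldimethylsilyloxy)-3,7-dimethylnona-2,6-dien-8-ynoate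
Product: 12 (2E,5S,6E)-9-(tert-butyldimethylsilyl)-5-(tert-butyldimethylsilyloxy)-3,7-dimethylnona-2,6-dien-8-ynoic acid
Conditions: LiOH·H2O, THF/MeOH/H2O, 40 °C; then 1 M HCl to pH 4, 0 °C
Reagents that add atoms: lithium hydroxide, [Li+].[OH-]
Why: Saponification of the methyl ester should leave both the secondary silyl ether and the hindered alkynylsilane intact.

Step 7
Reactants: 12 (2E,5S,6E)-9-(tert-butyldimethylsilyl)-5-(tert-butyldimethylsilyloxy)-3,7-dimethylnona-2,6-dien-8-ynoic acid
Product: 15 4-(tert-butyldimethylsilyloxy)-7-methyl-2-methylene-7-[(tert-butyldimethylsilyl)ethynyl]bicyclo[3.1.1]heptan-6-one (silyloxy group on the side of the C6 carbonyl bridge; C7 methyl syn to the C2–C4 bridge), via acid chloride 13 (not isolated), via vinylketene 14 (not isolated)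
Conditions: 1-chloro-N,N,2-trimethylprop-1-en-1-amine, CH2Cl2, 0 °C → rt; then slow addition to Et3N (3 equiv), toluene, 110 °C (0.01 M)
Reagents that add atoms: none
Why: Triethylamine removes a proton from the methyl group cis to the acyl chloride and the resulting vinylketene should undergo the known crossed intramolecular ketene–alkene [2+2]; the carbonyl carbon bonds to C6 of the chain and the ketene α-carbon to the propargylically stabilised C7, suprafacial addition to the E-alkene places the methyl syn to the three-carbon bridge, and the silyloxy-bearing carbon avoids that methyl (allylic strain) so that the C5 stereocentre fixes the absolute configuration of both bridgeheads and the quaternary bridge.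

Step 8
Reactants: 15 4-(tert-butyldimethylsilyloxy)-7-methyl-2-methylene-7-[(tert-butyldimethylsilyl)ethynyl]bicyclo[3.1.1]heptan-6-one; 16 isobutyronitrile
Product: 19 O-[6-(2-cyanopropan-2-yl)-4-(tert-butyldimethylsilyloxy)-7-methyl-2-methylene-7-[(tert-butyldimethylsilyl)ethynyl]bicyclo[3.1.1]heptan-6-yl] S-methyl dithiocarbonate, via lithiated nitrile 17 (not isolated), via lithium alkoxide 18 (not isolated)
Conditions: 16, LDA, THF, −78 °C; 15, −78 °C; CS2, DMPU, −78 → 0 °C; MeI
Reagents that add atoms: carbon disulfide, S=C=S; iodomethane, CI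
Why: 1,2-Addition of the nitrile-stabilised tertiary carbanion to the strained cyclobutanone, which cannot enolise because both α-positions are bridgeheads, should enter anti to the C2–C4 bridge, and the alkoxide is trapped in the same flask as the xanthate; the configuration at C6 is of no consequence because it is reset in step 9.

Step 9
Reactants: 19 O-[6-(2-cyanopropan-2-yl)-4-(tert-butyldimethylsilyloxy)-7-methyl-2-methylene-7-[(tert-butyldimethylsilyl)ethynyl]bicyclo[3.1.1]heptan-6-yl] S-methyl dithiocarbonate
Product: 20 2-[4-(tert-butyldimethylsilyloxy)-7-methyl-2-methylene-7-[(tert-butyldimethylsilyl)ethynyl]bicyclo[3.1.1]heptan-6-yl]-2-methylpropanenitrile (6-H syn to the C2–C4 bridge; cyanopropyl group facing the alkynyl group)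
Conditions: Bu3SnH (1.5 equiv), AIBN (cat.), toluene, 100 °C
Reagents that add atoms: none
Why: Barton–McCombie deoxygenation of a tertiary xanthate that has no β-hydrogen available for Chugaev elimination; the tertiary cyclobutyl radical should take hydrogen on the face under the three-carbon bridge because that pocket can hold only hydrogen and the bulky cyanopropyl group can sit only anti to the bridge, which sets C5 of the target.

Step 10
Reactants: 20 2-[4-(tert-butyldimethylsilyloxy)-7-methyl-2-methylene-7-[(tert-butyldimethylsilyl)ethynyl]bicyclo[3.1.1]heptan-6-yl]-2-methylpropanenitrile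
Product: 22 2-[4-(tert-butyldimethylsilyloxy)-7-methyl-2-methylene-7-[(tert-butyldimethylsilyl)ethynyl]bicyclo[3.1.1]heptan-6-yl]-2-methylpropanal, via aldimine 21 (not isolated)
Conditions: DIBAL-H (1.3 equiv), toluene, −78 → −20 °C; 1 M HCl, 0 °C
Reagents that add atoms: water, O
Why: Partial reduction of a hindered tertiary nitrile with DIBAL-H stops at the aluminium aldimine, which hydrolyses to the non-enolisable aldehyde before any ketone is present in the molecule.

Step 11
Reactants: 22 2-[4-(tert-butyldimethylsilyloxy)-7-methyl-2-methylene-7-[(tert-butyldimethylsilyl)ethynyl]bicyclo[3.1.1]heptan-6-yl]-2-methylpropanal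
Product: 23 2-(7-ethynyl-4-hydroxy-7-methyl-2-methylenebicyclo[3.1.1]heptan-6-yl)-2-methylpropanal
Conditions: TBAF (2.5 equiv), AcOH (buffer), THF, 0 °C → rt
Reagents that add atoms: none
Why: Fluoride should cleave the silyl ether and the alkynylsilane in one operation, and the aldehyde has no α-hydrogen to suffer under the basic conditions.

Step 12
Reactants: 23 2-(7-ethynyl-4-hydroxy-7-methyl-2-methylenebicyclo[3.1.1]heptan-6-yl)-2-methylpropanal
Product: 25 2-(6-ethynyl-4,6-dimethyl-2-oxobicyclo[3.1.1]hept-3-en-7-yl)-2-methylpropanal, via β,γ-unsaturated ketone 24 (not isolated)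
Conditions: DMP, NaHCO3, CH2Cl2, rt; then DBU (cat.), CH2Cl2, rt
Reagents that add atoms: none
Why: Dess–Martin oxidation removes the auxiliary carbinol stereocentre, and base-catalysed migration of the exocyclic β,γ-double bond into conjugation gives the thermodynamically favoured verbenone-type enone.

Step 13
Reactants: 25 2-(6-ethynyl-4,6-dimethyl-2-oxobicyclo[3.1.1]hept-3-en-7-yl)-2-methylpropanal
Product: 26 2-(6-acetyl-4,6-dimethyl-2-oxobicyclo[3.1.1]hept-3-en-7-yl)-2-methylpropanal (acetyl and formylpropyl groups both anti to the enone bridge, facing each other)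
Conditions: (IPr)AuCl (2 mol%), AgSbF6 (2 mol%), 1,4-dioxane/H2O, 60 °C
Reagents that add atoms: water, O
Why: Gold(I)-catalysed Markovnikov hydration of the terminal alkyne should give the methyl ketone under conditions that the enone and the aldehyde tolerate.

Step 14
Reactants: 26 2-(6-acetyl-4,6-dimethyl-2-oxobicyclo[3.1.1]hept-3-en-7-yl)-2-methylpropanal; 27 tiglaldehyde ((E)-2-methylbut-2-enal)
Product: 30 (4R,5S,7R,9R,10R,11R)-9-hydroxy-7-tigloyloxylongipin-2-en-1-one, via aldol 28 (not isolated), via hemiacetal 29 (not isolated)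
Conditions: La(OTf)3 (10 mol%), BINOL (30 mol%, the antipode that gives the 7R product), n-BuLi (56 mol%), THF, −20 °C, 26 (0.02 M); then 27 (3 equiv, slow addition), −20 → 0 °C
Reagents that add atoms: none
Why: Proposed new method: the binaphthoxide-bound lanthanum base enolises the only enolisable ketone position (C8H3, since C10 is quaternary) and the enolate adds to the non-enolisable C7 aldehyde (C6 is quaternary) in a 7-(enolendo)-exo-trig aldol that closes the seven-membered ring through C7–C8; the aldolate oxygen then adds to tiglaldehyde and the metal-bound hemiacetal 29 transfers hydride to the C9 carbonyl through a chair-like six-membered transition state, which fixes the tiglate on O7, frees O9 and sets C9 anti to C7. The closest known reaction types are the lithium- or lanthanide-mediated aldol–Tishchenko reaction of ketones with two equivalents of one aldehyde, its chiral lanthanum–lithium–BINOL variant and the Evans–Tishchenko reduction of β-hydroxy ketones; new here are the intramolecular aldol partner, the different and conjugated hydride-donor aldehyde, and the use of the catalyst to choose between diastereomeric aldolates. C7 is the one stereocentre the substrate cannot dictate, because the two faces of the aldehyde differ only through the remote C1=O and C3–Me ends of the bridge on the other side of the cyclobutane; the pair of aldolates, which interconvert by retro-aldol, is therefore to be resolved by the chiral catalyst in the irreversible hydride transfer, with no mismatched case. C9 follows from C7 by intramolecular hydride delivery (1,3-anti), and the trans-1,3 arrangement on the ring should keep the tiglate from migrating to O9. The step needs ring closure to outrun addition of the enolate to tiglaldehyde, which the tether and the late, slow addition of 27 should secure, and it needs the enone to stay out, which it should because its only acidic position (the C3 methyl) gives a dienolate that reprotonates without consequence.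

Step 15
Reactants: 30 (4R,5S,7R,9R,10R,11R)-9-hydroxy-7-tigloyloxylongipin-2-en-1-one; 31 angelic acid ((Z)-2-methylbut-2-enoic acid)
Product: 33 (4R,5S,7R,9R,10R,11R)-9-angeloyloxy-7-tigloyloxylongipin-2-en-1-one, via mixed anhydride 32 (not isolated)
Conditions: 31, 2,4,6-trichlorobenzoyl chloride, Et3N, toluene, rt; then 30, toluene, 80 °C (no DMAP)
Reagents that add atoms: none
Why: Yamaguchi-type mixed-anhydride esterification without a nucleophilic catalyst is the established way to acylate a hindered secondary alcohol with angelic acid without Z to E isomerisation, and it leaves the C7 tiglate and the enone untouched.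

**Compound list**

1 | (E)-3-methylpent-2-en-4-yn-1-ol | OC/C=C(\C)C#C | starting material
2 | dilithio derivative of 1 | [Li+].[Li+].[O-]C/C=C(\C)C#[C-] | intermediate
3 | O,C-bis(tert-butyldimethylsilyl) derivative of 1 | CC(C)(C)[Si](C)(C)OC/C=C(\C)C#C[Si](C)(C)C(C)(C)C | intermediate
4 | (E)-5-(tert-butyldimethylsilyl)-3-methylpent-2-en-4-yn-1-ol | OC/C=C(\C)C#C[Si](C)(C)C(C)(C)C | intermediate
5 | (E)-5-(tert-butyldimethylsilyl)-3-methylpent-2-en-4-ynal | O=C/C=C(\C)C#C[Si](C)(C)C(C)(C)C | intermediate
6 | methyl 3-methylbut-2-enoate | COC(=O)C=C(C)C | starting material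
7 | lithium dienolate of 6 | [Li+].COC([O-])=CC(C)=C | intermediate
8 | 1-methoxy-3-methyl-1-(tert-butyldimethylsilyloxy)buta-1,3-diene | COC(O[Si](C)(C)C(C)(C)C)=CC(C)=C | intermediate
9 | trichlorosilyl ether of 10 | COC(=O)/C=C(\C)C[C@H](O[Si](Cl)(Cl)Cl)/C=C(\C)C#C[Si](C)(C)C(C)(C)C | intermediate
10 | methyl (2E,5S,6E)-9-(tert-butyldimethylsilyl)-5-hydroxy-3,7-dimethylnona-2,6-dien-8-ynoate | COC(=O)/C=C(\C)C[C@H](O)/C=C(\C)C#C[Si](C)(C)C(C)(C)C | intermediate
11 | 5-O-TBS ether of 10 | COC(=O)/C=C(\C)C[C@H](O[Si](C)(C)C(C)(C)C)/C=C(\C)C#C[Si](C)(C)C(C)(C)C | intermediate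
12 | (2E,5S,6E)-9-(tert-butyldimethylsilyl)-5-(tert-butyldimethylsilyloxy)-3,7-dimethylnona-2,6-dien-8-ynoic acid | OC(=O)/C=C(\C)C[C@H](O[Si](C)(C)C(C)(C)C)/C=C(\C)C#C[Si](C)(C)C(C)(C)C | intermediate
13 | acid chloride of 12 | ClC(=O)/C=C(\C)C[C@H](O[Si](C)(C)C(C)(C)C)/C=C(\C)C#C[Si](C)(C)C(C)(C)C | intermediate
14 | vinylketene from 13 | O=C=CC(=C)C[C@H](O[Si](C)(C)C(C)(C)C)/C=C(\C)C#C[Si](C)(C)C(C)(C)C | intermediate
15 | 4-(tert-butyldimethylsilyloxy)-7-methyl-2-methylene-7-[(tert-butyldimethylsilyl)ethynyl]bicyclo[3.1.1]heptan-6-one | O=C2[C@H]3[C@@H](O[Si](C)(C)C(C)(C)C)CC(=C)[C@@H]2[C@@]3(C)C#C[Si](C)(C)C(C)(C)C | intermediate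
16 | isobutyronitrile | CC(C)C#N | starting material
17 | lithiated isobutyronitrile | [Li+].CC(C)=C=[N-] | intermediate
18 | lithium alkoxide adduct of 15 and 17 | [Li+].N#CC(C)(C)[C@]2([O-])[C@H]3[C@@H](O[Si](C)(C)C(C)(C)C)CC(=C)[C@@H]2[C@@]3(C)C#C[Si](C)(C)C(C)(C)C | intermediate
19 | S-methyl xanthate of the tertiary alcohol | N#CC(C)(C)[C@]2(OC(=S)SC)[C@H]3[C@@H](O[Si](C)(C)C(C)(C)C)CC(=C)[C@@H]2[C@@]3(C)C#C[Si](C)(C)C(C)(C)C | intermediate
20 | 2-[4-(tert-butyldimethylsilyloxy)-7-methyl-2-methylene-7-[(tert-butyldimethylsilyl)ethynyl]bicyclo[3.1.1]heptan-6-yl]-2-methylpropanenitrile | N#CC(C)(C)[C@@H]2[C@H]3[C@@H](O[Si](C)(C)C(C)(C)C)CC(=C)[C@@H]2[C@@]3(C)C#C[Si](C)(C)C(C)(C)C | intermediate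
21 | aldimine from 20 (as its aluminium complex) | N=CC(C)(C)[C@@H]2[C@H]3[C@@H](O[Si](C)(C)C(C)(C)C)CC(=C)[C@@H]2[C@@]3(C)C#C[Si](C)(C)C(C)(C)C | intermediate
22 | aldehyde corresponding to nitrile 20 | O=CC(C)(C)[C@@H]2[C@H]3[C@@H](O[Si](C)(C)C(C)(C)C)CC(=C)[C@@H]2[C@@]3(C)C#C[Si](C)(C)C(C)(C)C | intermediate
23 | 2-(7-ethynyl-4-hydroxy-7-methyl-2-methylenebicyclo[3.1.1]heptan-6-yl)-2-methylpropanal | O=CC(C)(C)[C@@H]2[C@H]3[C@@H](O)CC(=C)[C@@H]2[C@@]3(C)C#C | intermediate
24 | β,γ-unsaturated ketone from 23 | O=CC(C)(C)[C@@H]2[C@H]3C(=O)CC(=C)[C@@H]2[C@@]3(C)C#C | intermediate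
25 | 2-(6-ethynyl-4,6-dimethyl-2-oxobicyclo[3.1.1]hept-3-en-7-yl)-2-methylpropanal | O=CC(C)(C)[C@@H]2[C@H]3C(=O)C=C(C)[C@@H]2[C@@]3(C)C#C | intermediate
26 | 2-(6-acetyl-4,6-dimethyl-2-oxobicyclo[3.1.1]hept-3-en-7-yl)-2-methylpropanal | O=CC(C)(C)[C@@H]2[C@H]3C(=O)C=C(C)[C@@H]2[C@@]3(C)C(C)=O | intermediate
27 | tiglaldehyde | C/C=C(\C)C=O | starting material
28 | (7R)-7-hydroxylongipin-2-ene-1,9-dione (aldol) | O=C1C[C@@H](O)C(C)(C)[C@@H]2[C@H]3C(=O)C=C(C)[C@@H]2[C@]31C | intermediate
29 | hemiacetal of 28 with tiglaldehyde | O=C1C[C@@H](OC(O)/C(C)=C/C)C(C)(C)[C@@H]2[C@H]3C(=O)C=C(C)[C@@H]2[C@]31C | intermediate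
30 | (4R,5S,7R,9R,10R,11R)-9-hydroxy-7-tigloyloxylongipin-2-en-1-one | O[C@@H]1C[C@@H](OC(=O)/C(C)=C/C)C(C)(C)[C@@H]2[C@H]3C(=O)C=C(C)[C@@H]2[C@]31C | intermediate
31 | angelic acid | C/C=C(/C)C(O)=O | starting material
32 | angelic 2,4,6-trichlorobenzoic anhydride | C/C=C(/C)C(=O)OC(=O)c1c(Cl)cc(Cl)cc1Cl | intermediate
33 | (4R,5S,7R,9R,10R,11R)-9-angeloyloxy-7-tigloyloxylongipin-2-en-1-one | C/C=C(/C)C(=O)O[C@@H]1C[C@@H](OC(=O)/C(C)=C/C)C(C)(C)[C@@H]2[C@H]3C(=O)C=C(C)[C@@H]2[C@]31C | target

**Totals**

Total step count: 15. Longest linear sequence: 14 steps (steps 1, 2, 4–15; step 3 is a one-step side branch).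

**Steps most likely to fail**

Step 14 (proposed new method). The catalyst may fail to discriminate between the two interconverting aldolates in the hydride transfer, or the enolate may add to tiglaldehyde instead of closing the ring. The fallback uses known chemistry and runs from 26 back to 30. Base-mediated aldol condensation of 26 (KOt-Bu, t-BuOH, 50 °C) should give the cycloheptenone F1. Copper-catalysed enantioselective conjugate borylation (CuCl, (R,S)-Josiphos, NaOt-Bu, B2pin2, MeOH, THF) should give the β-boryl ketone F2 with the ligand setting C7; the hindered, β,β-disubstituted bicyclic enone should not compete. Oxidation with NaBO3 should give the β-hydroxy ketone 28, here isolated, and SmI2-catalysed Evans–Tishchenko reduction with tiglaldehyde 27 (THF, −10 °C) should return to 30.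

Step 7. The vinylketene may oligomerise before it adds to the enyne, whose alkene is deactivated by the allylic silyloxy group, or the facial preference may erode at 110 °C. The fallback runs from 12 back to 15. The acid is converted through the same chloroenamine activation and dimethylamine into the N,N-dimethylamide F3. Tf2O and 2,4,6-collidine in 1,2-dichloroethane should generate the far more electrophilic vinylketeniminium triflate F4, which should undergo the same crossed [2+2] at or below room temperature to the cyclobutaniminium triflate F5. Hydrolysis with aqueous NaHCO3 returns to ketone 15.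

Step 9 (together with the xanthate formation of step 8). The crowded tertiary alkoxide may resist thioacylation, or the bulky stannane may deliver hydrogen to the lower face of the cyclobutyl radical and give the C6 epimer. The fallback runs from 15 back to 20. Horner–Wadsworth–Emmons olefination of 15 with diethyl (1-cyanoethyl)phosphonate (NaH, THF) should give the alkylidene nitrile F6. Magnesium in methanol should reduce the conjugated double bond, the ring carbon being protonated by the small donor methanol, to give the secondary nitrile F7. α-Methylation (LDA, THF, −78 °C; MeI) then gives 20.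

Further compounds
F1 | step 14 | longipina-2,7-diene-1,9-dione (cycloheptenone from aldol condensation of 26) | O=C1C=CC(C)(C)[C@@H]2[C@H]3C(=O)C=C(C)[C@@H]2[C@]31C
F2 | step 14 | (7R)-7-(pinacolatoboryl)longipin-2-ene-1,9-dione | O=C1C[C@@H](B4OC(C)(C)C(C)(C)O4)C(C)(C)[C@@H]2[C@H]3C(=O)C=C(C)[C@@H]2[C@]31C
F3 | step 7 | N,N-dimethylamide of acid 12 | CN(C)C(=O)/C=C(\C)C[C@H](O[Si](C)(C)C(C)(C)C)/C=C(\C)C#C[Si](C)(C)C(C)(C)C
F4 | step 7 | vinylketeniminium triflate from F3 | C[N+](C)=C=CC(=C)C[C@H](O[Si](C)(C)C(C)(C)C)/C=C(\C)C#C[Si](C)(C)C(C)(C)C.[O-]S(=O)(=O)C(F)(F)F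
F5 | step 7 | N,N-dimethyl cyclobutaniminium triflate corresponding to ketone 15 | C[N+](C)=C2[C@H]3[C@@H](O[Si](C)(C)C(C)(C)C)CC(=C)[C@@H]2[C@@]3(C)C#C[Si](C)(C)C(C)(C)C.[O-]S(=O)(=O)C(F)(F)F
F6 | step 9 | 2-(bicyclo[3.1.1]heptan-6-ylidene)propanenitrile derived from 15 | N#CC(C)=C2[C@H]3[C@@H](O[Si](C)(C)C(C)(C)C)CC(=C)[C@@H]2[C@@]3(C)C#C[Si](C)(C)C(C)(C)C
F7 | step 9 | 2-(bicyclo[3.1.1]heptan-6-yl)propanenitrile (mono-methyl precursor of 20) | N#CC(C)[C@@H]2[C@H]3[C@@H](O[Si](C)(C)C(C)(C)C)CC(=C)[C@@H]2[C@@]3(C)C#C[Si](C)(C)C(C)(C)C
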